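**Retrosynthetic overview**

1. Numbering: O1, C2 (heptyl), C3, C4 (=O), C4a, C5, C6 (decyl), O7, C8 (=O), C8a; ring A is the lactone (C4a–C5–C6–O7–C8–C8a), ring B the pyranone (O1–C2–C3–C4–C4a–C8a).
2. C2 (S) is set last, by ligand-controlled copper hydride 1,4-reduction of the C2=C3 bond of the 4-pyranone that stands one oxidation level above the target in ring B.
3. That 4-pyranone is disconnected at C4a=C8a, C2–C3 and O1–C2 into an acyclic methyl oxalate of (R)-5-hydroxypentadecan-2-one plus an octanoyl donor; forward, one pot closes ring A first (Dieckmann, C4a–C8a), then joins C2 to C3 (dianion acylation), then closes ring B (acid, O1–C2).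
4. Enabling feature: ring B is a cyclodehydrated 1,3,5-tricarbonyl array (C2, C4, C8a) in which C3 and C4a are the two α-carbons of the C4 ketone, and C8–C8a is an oxalyl unit tethered through O7 to C6, two atoms from C4a.
5. The keto oxalate comes from (R)-1,2-epoxydodecane, which supplies C6 (R), by methallyl Grignard opening, oxalylation and ozonolysis.

Key step: step 4

Assumption: (R)-1,2-epoxydodecane and N-methoxy-N-methyloctanamide are taken as catalogue compounds, and the antipode of the bisphosphine in step 5 is chosen by analogy and would be confirmed in a first run.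

**Route**

Step 1
Reactants: 1 (R)-1,2-epoxydodecane; 2 2-methylallylmagnesium chloride
Product: 3 (R)-2-methylpentadec-1-en-5-ol
Conditions: CuI (10 mol%), THF, −30 → 0 °C; aq NH4Cl
Reagents that add atoms: 2-methylallylmagnesium chloride (compound 2), CC(=C)C[Mg]Cl
Why: Copper-catalysed SN2 ring opening of a terminal epoxide by an allylic Grignard reagent takes place at the unsubstituted carbon, so the carbinol centre (the later C6) keeps the R configuration of 1 and no new stereocentre is made.

Step 2
Reactants: 3 (R)-2-methylpentadec-1-en-5-ol; 4 methyl chlorooxoacetate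
Product: 5 methyl (R)-2-methylpentadec-1-en-5-yl oxalate
Conditions: pyridine, DMAP (cat.), CH2Cl2, 0 °C
Reagents that add atoms: methyl chlorooxoacetate (compound 4), COC(=O)C(=O)Cl
Why: DMAP-catalysed acylation of the secondary alcohol by the acid chloride end of 4 (nucleophilic acyl substitution) should give the mixed oxalate without touching the stereocentre or the alkene.

Step 3
Reactants: 5 methyl (R)-2-methylpentadec-1-en-5-yl oxalate
Product: 7 methyl (R)-2-oxopentadecan-5-yl oxalate, via ozonide 6 (not isolated)
Conditions: O3, CH2Cl2, −78 °C; then PPh3, −78 °C → rt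
Reagents that add atoms: ozone, [O-][O+]=O
Why: Ozonolysis (Criegee mechanism) of the electron-rich 1,1-disubstituted alkene with reductive PPh3 work-up of ozonide 6 should unveil the methyl ketone, while the electron-poor oxalate is inert to ozone.

Step 4
Reactants: 7 methyl (R)-2-oxopentadecan-5-yl oxalate; 8 N-methoxy-N-methyloctanamide
Product: 11 (R)-6-decyl-2-heptyl-5,6-dihydropyrano[3,4-b]pyran-4,8-dione, via Dieckmann lactone 9 (not isolated), via triketone 10 (not isolated)
Conditions: NaH (2.2 equiv), MeOH (cat.), THF, 0 °C → rt; LiN(iPr)2 (1.3 equiv), −78 °C; 8, −78 → 0 °C; aq HCl; crude in CF3CO2H/CH2Cl2, rt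
Reagents that add atoms: N-methoxy-N-methyloctanamide (compound 8), CCCCCCCC(=O)N(C)OC
Why: NaH, with the methoxide it liberates, enolises the ketone reversibly, and the C4a enolate attacks the oxalyl unit in a Dieckmann (intramolecular Claisen) condensation, 6-exo-trig at the ester carbonyl, which closes ring A and makes the C4a–C8a bond as the sodium enolate of 9. LiN(iPr)2 then removes a proton from the acetyl methyl group (1,3-dicarbonyl dianion), and this terminal carbanion, the later C3, attacks Weinreb amide 8 to form the C2–C3 bond as a stable chelate that acid releases as triketone 10. In acid the enol oxygen on C8a adds to the new C2 ketone (6-exo-trig) and water is lost, which closes ring B as a 4-pyranone and fixes C4a=C8a as the enol-ether double bond. The closest known reaction types are the Claisen condensation of ketones with oxalates, the γ-acylation of β-diketone dianions and the acid cyclodehydration of 1,3,5-triketones to 4-pyranones. No stereocentre is formed, and C6, which bears no acidic hydrogen, should be untouched. The step needs ring A to close from C4a and not from the methyl group, which six-membered against seven- or eight-membered transition states should secure under equilibrating enolisation, and it needs the second deprotonation at the methyl group, the only CH left that is α to a carbonyl.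

Step 5
Reactants: 11 (R)-6-decyl-2-heptyl-5,6-dihydropyrano[3,4-b]pyran-4,8-dione
Product: 12 (2S,6R)-6-decyl-2-heptyl-2,3,5,6-tetrahydropyrano[3,4-b]pyran-4,8-dione
Conditions: Cu(OAc)2 (5 mol%), (R)-DTBM-SEGPHOS (5.5 mol%), (EtO)2MeSiH, t-BuOH, toluene, −20 °C; aq NH4Cl
Reagents that add atoms: none
Why: Asymmetric copper hydride conjugate reduction, the reaction type that turns 2-alkylchromones into 2-alkylchromanones, should deliver hydride to C2 of the trisubstituted C2=C3 bond (the tetrasubstituted C4a=C8a bond is too hindered), with the chiral bisphosphine and not the remote C6 centre setting the 2S configuration and t-BuOH protonating the copper enolate before β-elimination of the ring oxygen can open ring B.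

**Compound list**

1 | (R)-1,2-epoxydodecane | CCCCCCCCCC[C@@H]1CO1 | starting material
2 | 2-methylallylmagnesium chloride | CC(=C)C[Mg]Cl | starting material
3 | (R)-2-methylpentadec-1-en-5-ol | CCCCCCCCCC[C@@H](O)CCC(C)=C | intermediate
4 | methyl chlorooxoacetate | COC(=O)C(=O)Cl | starting material
5 | methyl (R)-2-methylpentadec-1-en-5-yl oxalate | CCCCCCCCCC[C@@H](OC(=O)C(=O)OC)CCC(C)=C | intermediate
6 | methyl (3R)-1-(3-methyl-1,2,4-trioxolan-3-yl)tridecan-3-yl oxalate (secondary ozonide, both configurations at the trioxolane carbon) | CCCCCCCCCC[C@@H](OC(=O)C(=O)OC)CCC1(C)OCOO1 | intermediate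
7 | methyl (R)-2-oxopentadecan-5-yl oxalate | CCCCCCCCCC[C@@H](OC(=O)C(=O)OC)CCC(C)=O | intermediate
8 | N-methoxy-N-methyloctanamide | CCCCCCCC(=O)N(C)OC | starting material
9 | (R)-4-acetyl-6-decyl-3-hydroxy-5,6-dihydro-2H-pyran-2-one (in the flask as its sodium enolate) | CCCCCCCCCC[C@@H]1CC(C(C)=O)=C(O)C(=O)O1 | intermediate
10 | (R)-6-decyl-3-hydroxy-4-(3-oxodecanoyl)-5,6-dihydro-2H-pyran-2-one | CCCCCCCCCC[C@@H]1CC(C(=O)CC(=O)CCCCCCC)=C(O)C(=O)O1 | intermediate
11 | (R)-6-decyl-2-heptyl-5,6-dihydropyrano[3,4-b]pyran-4,8-dione | CCCCCCCCCC[C@@H]1CC2=C(OC(CCCCCCC)=CC2=O)C(=O)O1 | intermediate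
12 | (2S,6R)-6-decyl-2-heptyl-2,3,5,6-tetrahydropyrano[3,4-b]pyran-4,8-dione | CCCCCCCCCC[C@@H]1CC2=C(O[C@@H](CCCCCCC)CC2=O)C(=O)O1 | target

**Count and risks**

Total step count: 5. Longest linear sequence: 5 steps (1 → 12).

Steps most likely to fail:

1. Step 5. What may go wrong: poor facial discrimination by the catalyst on a pyranone that lacks the benzo ring of the chromone precedents, competing 1,2-reduction of the C4 ketone, or β-elimination of the ring oxygen from the copper enolate followed by unselective reclosure, which would scramble C2. Fallback: it sets out from 7 and comes back at 12, bypassing 11. Dieckmann condensation alone (NaH, THF; aq HCl) should give 9 as an isolated compound. Double silylation (Me3SiOTf, Et3N, CH2Cl2, 0 °C) should give the bis-silyl dienol ether (R)-6-decyl-3-(trimethylsilyloxy)-4-[1-(trimethylsilyloxy)ethenyl]-5,6-dihydro-2H-pyran-2-one F1. A vinylogous Mukaiyama aldol addition of F1 to octanal catalysed by Ti(OiPr)4/BINOL (antipode chosen for the S alcohol), a reaction type known for 1,3-bis(silyloxy)dienes and aliphatic aldehydes, should give after mild acid (R)-6-decyl-3-hydroxy-4-[(S)-3-hydroxydecanoyl]-5,6-dihydro-2H-pyran-2-one F2. CF3CO2H should then cyclodehydrate F2 through O1–C8a closure, which does not touch C2, to give 12.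

2. Step 4. What may go wrong: enolisation towards the methyl group with intermolecular Claisen condensation, or proton transfer from the α-CH2 of the amide to the dianion so that acylation stalls at the stage of 9. Fallback: it sets out from 7 and comes back at 11. Dieckmann condensation alone should give 9 as an isolated compound. Octanoyl chloride and pyridine should acylate its enol oxygen to the enol ester (R)-4-acetyl-6-decyl-2-oxo-5,6-dihydro-2H-pyran-3-yl octanoate F3. A Baker–Venkataraman O-to-C acyl shift (KOC(CH3)3, THF, 0 °C) should form the C2–C3 bond within the molecule and give triketone 10, which CF3CO2H closes to 11.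

3. Step 3. What may go wrong: cleavage of the mixed oxalate by adventitious water during the reductive work-up of the ozonide or on silica. Fallback: it sets out from 1 and comes back at 7, so that the ketone is in place before the oxalate and no ozonolysis is needed. Lithiated acetone N,N-dimethylhydrazone (LiN(iPr)2, THF, 0 °C) should open epoxide 1 at its terminal carbon to (R)-5-hydroxypentadecan-2-one N,N-dimethylhydrazone F4. Hydrolysis (aq CuCl2, THF) should give (R)-5-hydroxypentadecan-2-one F5, in equilibrium with its cyclic hemiketal. Acylation of the open-chain alcohol with 4 (pyridine, CH2Cl2, 0 °C) should give 7.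

**Further compounds**

F1 | step 5 | (R)-6-decyl-3-(trimethylsilyloxy)-4-[1-(trimethylsilyloxy)ethenyl]-5,6-dihydro-2H-pyran-2-one | CCCCCCCCCC[C@@H]1CC(C(=C)O[Si](C)(C)C)=C(O[Si](C)(C)C)C(=O)O1
F2 | step 5 | (R)-6-decyl-3-hydroxy-4-[(S)-3-hydroxydecanoyl]-5,6-dihydro-2H-pyran-2-one | CCCCCCCCCC[C@@H]1CC(C(=O)C[C@@H](O)CCCCCCC)=C(O)C(=O)O1
F3 | step 4 | (R)-4-acetyl-6-decyl-2-oxo-5,6-dihydro-2H-pyran-3-yl octanoate | CCCCCCCCCC[C@@H]1CC(C(C)=O)=C(OC(=O)CCCCCCC)C(=O)O1
F4 | step 3 | (R)-5-hydroxypentadecan-2-one N,N-dimethylhydrazone | CCCCCCCCCC[C@@H](O)CCC(C)=NN(C)C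
F5 | step 3 | (R)-5-hydroxypentadecan-2-one | CCCCCCCCCC[C@@H](O)CCC(C)=O
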